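**Retrosynthetic overview**

1. Target 14 ⇒ its 8‑O‑methyl ether 12; the last step is a chelation‑controlled O‑demethylation next to the lactone C=O.
2. 12 ⇒ racemic gem‑bromo ester 11 by cutting C3–C4, the only C(sp3)–C(sp3) bond of the lactone ring (O2–C3–C4–C4a–C8a–C1). An enantioconvergent nickel‑catalysed reductive ring closure forms the one ring made in the route and its one stereocentre (C3, R) in the same operation.
3. Enabling feature: C3 is an O‑acylated carbinol carbon (O2 is the ester oxygen of the C1 carboxyl), so it sits at the aldehyde oxidation level and gives an α‑acyloxy radical from a C–Br bond. C4 is a benzylic CH2 on C4a, ortho to the carboxyl‑bearing C8a, so it can be a benzyl bromide. The C1(=O)–O2 ester already holds the two carbons 1,6 to each other.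
4. 11 ⇒ acyl bromide 3 + keto‑aldehyde 10 (fully atom‑economic addition of C(=O)–Br across CH=O); 3 ⇐ 2,4‑dimethoxy‑6‑methylbenzoic acid (acyl bromide, then benzylic bromination).
5. 10 ⇐ ozonolysis of 1‑pentylcycloheptene, a temporary seven‑membered carbocycle from cycloheptanone and pentylmagnesium bromide. The benzene ring is bought; the pyranone ring is the only ring formed (step 7).

Key step: step 7

Assumption: the C8 phenol is carried as its methyl ether (2,4‑dimethoxy‑6‑methylbenzoic acid taken as a catalogue compound), and the antipode of the nickel ligand that gives 3R cannot be predicted and is fixed by screening both.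

**Route**

Step 1
Reactants: 1 2,4‑dimethoxy‑6‑methylbenzoic acid
Product: 2 2,4‑dimethoxy‑6‑methylbenzoyl bromide
Conditions: (COBr)2 (1.2 equiv), DMF (cat.), CH2Cl2, 0 °C to rt; evaporate
Reagents that add atoms: oxalyl bromide, O=C(Br)C(=O)Br
Why: Acyl halide formation through the bromo‑iminium (Vilsmeier‑type) species from oxalyl bromide/DMF should convert the hindered, electron‑rich acid into the acyl bromide without touching the aryl methyl ethers.

Step 2
Reactants: 2 2,4‑dimethoxy‑6‑methylbenzoyl bromide
Product: 3 2‑(bromomethyl)‑4,6‑dimethoxybenzoyl bromide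
Conditions: NBS (1.05 equiv), AIBN (5 mol %), PhCF3, 85 °C, hν; filter, concentrate
Reagents that add atoms: N‑bromosuccinimide, O=C1CCC(=O)N1Br
Why: Wohl–Ziegler radical bromination should take a benzylic methyl hydrogen, the acyl bromide being inert to the radical chain and (unlike a free acid or alkyl ester) unable to lactonise onto the new CH2Br, while the non‑polar medium keeps ionic ring bromination down.

Step 3
Reactants: 4 cycloheptanone; 5 pentylmagnesium bromide
Product: 7 1‑pentylcycloheptan‑1‑ol, via bromomagnesium alkoxide 6 (not isolated)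
Conditions: THF, 0 °C to rt; then 1 M HCl, 0 °C
Reagents that add atoms: none
Why: Grignard 1,2‑addition of the pentyl nucleophile to the ketone carbonyl gives the tertiary alkoxide, which is protonated on work‑up.

Step 4
Reactants: 7 1‑pentylcycloheptan‑1‑ol
Product: 8 1‑pentylcyclohept‑1‑ene
Conditions: TsOH·H2O (5 mol %), toluene, reflux, Dean–Stark
Reagents that add atoms: none
Why: Acid‑catalysed E1 dehydration of the tertiary alcohol under thermodynamic control with water removal should favour the endocyclic trisubstituted (Zaitsev) alkene.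

Step 5
Reactants: 8 1‑pentylcyclohept‑1‑ene
Product: 10 7‑oxododecanal, via secondary ozonide 9 (not isolated)
Conditions: O3, CH2Cl2, –78 °C; then PPh3 (1.1 equiv), –78 °C to rt
Reagents that add atoms: ozone, [O-][O+]=O
Why: Criegee ozonolysis with reductive phosphine work‑up cleaves the ring C=C so that the pentyl‑bearing carbon becomes the ketone and the CH carbon the aldehyde, five ring methylenes apart, which is the carbonyl spacing the side chain needs.

Step 6
Reactants: 3 2‑(bromomethyl)‑4,6‑dimethoxybenzoyl bromide; 10 7‑oxododecanal
Product: 11 1‑bromo‑7‑oxododecyl 2‑(bromomethyl)‑4,6‑dimethoxybenzoate (racemic)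
Conditions: ZnBr2 (2 mol %), CH2Cl2, –20 to 0 °C; filter, concentrate, use at once
Reagents that add atoms: none
Why: Lewis‑acid‑catalysed 1,2‑addition of an acyl bromide across an aldehyde C=O (the classical 1‑haloalkyl ester synthesis) should be fast and selective for the aldehyde because the corresponding ketone adduct is disfavoured, and the new C–Br stereocentre is left racemic on purpose since step 7 is enantioconvergent.

Step 7
Reactants: 11 1‑bromo‑7‑oxododecyl 2‑(bromomethyl)‑4,6‑dimethoxybenzoate
Product: 12 (3R)‑6,8‑dimethoxy‑3‑(6‑oxoundecyl)‑3,4‑dihydro‑1H‑isochromen‑1‑one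
Conditions: NiBr2·glyme (10 mol %), chiral bis(oxazoline) ligand L* (12 mol %, antipode fixed by screening), Mn powder (3 equiv), DMA/THF, 0 °C, slow addition of 11 (≤0.02 M)
Reagents that add atoms: none
Why: Proposed new method: an intramolecular, enantioconvergent nickel‑catalysed reductive (cross‑electrophile) C(sp3)–C(sp3) coupling, in which the benzylic C–Br bond should add oxidatively to L*Ni(0), the benzyl–nickel species after reduction by Mn should abstract bromine from the tethered gem‑bromo ester, and the planar α‑acyloxyalkyl radical at C3 should be recaptured by the same nickel to give a seven‑membered Ni(III) metallacycle that reductively eliminates the C3–C4 bond. The closest known reaction types are the intermolecular nickel‑catalysed enantioconvergent alkyl–alkyl couplings of racemic 1‑bromoalkyl esters (aldehyde/acyl bromide adducts) with alkylnickel species generated in situ, and nickel‑catalysed reductive cyclisations of dihalides; the tethered benzyl partner and the lactone ring closure are what is new. The six‑membered lactone ring (O2–C3–C4–C4a–C8a–C1) is closed in a formal 6‑exo‑tet sense at C3 by C–C reductive elimination, the ester having to reach its s‑trans (lactone‑like) rotamer inside the nickelacycle. The C3 stereocentre is set under catalyst control by the chiral ligand at radical capture/reductive elimination, both enantiomers of 11 converging through the same achiral radical, so the 3R sense has to be secured by the choice of ligand antipode and verified. The step needs ring closure to outrun bimolecular benzyl–benzyl coupling and oligomerisation, β‑hydride loss to an enol ester and simple hydrodebromination; the 1,6‑tether, slow addition at high dilution, the different activation modes of the two C–Br bonds (two‑electron at the benzylic carbon, halogen‑atom transfer at the α‑acyloxy carbon) and the low temperature should secure this, with the ketone and aryl ethers as spectators.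

Step 8
Reactants: 12 (3R)‑6,8‑dimethoxy‑3‑(6‑oxoundecyl)‑3,4‑dihydro‑1H‑isochromen‑1‑one
Product: 14 (3R)‑8‑hydroxy‑6‑methoxy‑3‑(6‑oxoundecyl)‑3,4‑dihydro‑1H‑isochromen‑1‑one, via aryloxydichloroborane chelate 13 (not isolated)
Conditions: BCl3 (1.5 equiv, 1 M in CH2Cl2), CH2Cl2, –78 to 0 °C; then H2O
Reagents that add atoms: none
Why: Chelation‑controlled Lewis‑acid ether cleavage, in which BCl3 bound between the lactone carbonyl and the peri 8‑methoxy oxygen delivers chloride to that methyl group only, so the 6‑methoxy group, the lactone, the ketone and the C3 stereocentre (not involved) should be retained.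

**Compound list**

1 | 2,4‑dimethoxy‑6‑methylbenzoic acid | Cc1cc(OC)cc(OC)c1C(=O)O | starting material
2 | 2,4‑dimethoxy‑6‑methylbenzoyl bromide | Cc1cc(OC)cc(OC)c1C(=O)Br | intermediate
3 | 2‑(bromomethyl)‑4,6‑dimethoxybenzoyl bromide | BrCc1cc(OC)cc(OC)c1C(=O)Br | intermediate
4 | cycloheptanone | O=C1CCCCCC1 | starting material
5 | pentylmagnesium bromide | CCCCC[Mg]Br | starting material
6 | bromomagnesium 1‑pentylcycloheptan‑1‑olate | CCCCCC1(O[Mg]Br)CCCCCC1 | intermediate (not isolated)
7 | 1‑pentylcycloheptan‑1‑ol | CCCCCC1(O)CCCCCC1 | intermediate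
8 | 1‑pentylcyclohept‑1‑ene | CCCCCC1=CCCCCC1 | intermediate
9 | 1‑pentyl‑8,9,10‑trioxabicyclo[5.2.1]decane (secondary ozonide) | CCCCCC12CCCCCC(OO1)O2 | intermediate (not isolated)
10 | 7‑oxododecanal | CCCCCC(=O)CCCCCC=O | intermediate
11 | 1‑bromo‑7‑oxododecyl 2‑(bromomethyl)‑4,6‑dimethoxybenzoate (racemic) | CCCCCC(=O)CCCCCC(Br)OC(=O)c1c(CBr)cc(OC)cc1OC | intermediate
12 | (3R)‑6,8‑dimethoxy‑3‑(6‑oxoundecyl)‑3,4‑dihydro‑1H‑isochromen‑1‑one | CCCCCC(=O)CCCCC[C@@H]1Cc2cc(OC)cc(OC)c2C(=O)O1 | intermediate
13 | (3R)‑8‑[(dichloroboranyl)oxy]‑6‑methoxy‑3‑(6‑oxoundecyl)‑3,4‑dihydro‑1H‑isochromen‑1‑one | CCCCCC(=O)CCCCC[C@@H]1Cc2cc(OC)cc(OB(Cl)Cl)c2C(=O)O1 | intermediate (not isolated)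
14 | (3R)‑8‑hydroxy‑6‑methoxy‑3‑(6‑oxoundecyl)‑3,4‑dihydro‑1H‑isochromen‑1‑one | CCCCCC(=O)CCCCC[C@@H]1Cc2cc(OC)cc(O)c2C(=O)O1 | target

**Step count and risks**

Total step count: 8. Longest linear sequence: 6 steps (steps 3, 4, 5, 6, 7, 8 from cycloheptanone); the aryl branch is 5 steps (1, 2, 6, 7, 8).

Steps most likely to fail:

1. Step 7 (carries the label). The ring closure may lose to intermolecular benzyl–benzyl coupling or oligomerisation, the α‑acyloxyalkyl–nickel may lose a β‑hydride to give an enol ester, or facial discrimination at radical capture may be poor. The fallback uses known chemistry, sets out from 1 and 10 and returns at 12.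
   - Acid 1 is doubly deprotonated (LDA, 2.2 equiv, THF, –78 °C) to lithium 2‑(lithiomethyl)‑4,6‑dimethoxybenzoate F1.
   - F1 is added inversely to the aldehyde carbonyl of 10 at –78 °C; acidification (aq. HCl) in the same operation should close racemic 6,8‑dimethoxy‑3‑(6‑oxoundecyl)‑3,4‑dihydro‑1H‑isochromen‑1‑one F2 (toluate‑dianion/aldehyde lactonisation).
   - Radical bromination at C4 (NBS, AIBN, PhCF3, 80 °C) should give 4‑bromo‑6,8‑dimethoxy‑3‑(6‑oxoundecyl)‑3,4‑dihydro‑1H‑isochromen‑1‑one F3.
   - Dehydrobromination (Et3N, CH2Cl2, rt) should give the isocoumarin 6,8‑dimethoxy‑3‑(6‑oxoundecyl)‑1H‑isochromen‑1‑one F4.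
   - Asymmetric hydrogenation of the C3=C4 enol‑lactone bond (H2, chiral Ru–NHC–diamine catalyst of the antipode that gives 3R), a known reaction class for 3‑substituted isocoumarins, sets C3. The side‑chain ketone is expected to be reduced as well, giving (3R)‑3‑(6‑hydroxyundecyl)‑6,8‑dimethoxy‑3,4‑dihydro‑1H‑isochromen‑1‑one F5 as a carbinol epimer mixture.
   - Dess–Martin oxidation (CH2Cl2, rt) returns 12.

2. Step 2. Ionic bromination of the electron‑rich ring (positions between and beside the methoxy groups) and over‑bromination to the dibromomethyl compound may compete with the radical chain. The fallback sets out from 1 and returns at 3, replacing the radical bromination by halogenation of a preformed benzylic carbanion.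
   - Lateral dilithiation of 1 (LDA, 2.2 equiv, THF, –78 °C) gives the same dianion, lithium 2‑(lithiomethyl)‑4,6‑dimethoxybenzoate F1.
   - F1 is added inversely to excess 1,2‑dibromoethane; the resulting benzylic bromide should lactonise in the same pot to 5,7‑dimethoxy‑2‑benzofuran‑1(3H)‑one F6.
   - Ring opening of F6 with dibromotriphenylphosphorane (PhCl, reflux), the known cleavage of lactones to ω‑bromoacyl bromides, should give 3.

3. Step 6. Lewis‑acid‑promoted intramolecular aldolisation of the 1,7‑keto‑aldehyde (six‑membered ring), reversal of the addition, or HBr loss from the gem‑bromo ester on concentration may erode the adduct. The fallback sets out from 3 and 10 and returns at 12 without a new compound: isolation of 11 is abandoned for a three‑component domino. Compounds 3 and 10 are combined at –20 °C in DMA/THF without zinc salt (the amide solvent promotes the addition) and this solution is fed slowly into the Ni/L*/Mn mixture of step 7, so that the adduct is consumed by the nickel cycle as it forms, in the manner of known multicomponent couplings of aldehyde/acyl bromide adducts.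

**Further compounds**

F1 | step 7 | lithium 2‑(lithiomethyl)‑4,6‑dimethoxybenzoate | [Li]Cc1cc(OC)cc(OC)c1C(=O)O[Li]
F2 | step 7 | racemic 6,8‑dimethoxy‑3‑(6‑oxoundecyl)‑3,4‑dihydro‑1H‑isochromen‑1‑one | CCCCCC(=O)CCCCCC1Cc2cc(OC)cc(OC)c2C(=O)O1
F3 | step 7 | 4‑bromo‑6,8‑dimethoxy‑3‑(6‑oxoundecyl)‑3,4‑dihydro‑1H‑isochromen‑1‑one (diastereomer mixture) | CCCCCC(=O)CCCCCC1OC(=O)c2c(OC)cc(OC)cc2C1Br
F4 | step 7 | 6,8‑dimethoxy‑3‑(6‑oxoundecyl)‑1H‑isochromen‑1‑one | CCCCCC(=O)CCCCCC1=Cc2cc(OC)cc(OC)c2C(=O)O1
F5 | step 7 | (3R)‑3‑(6‑hydroxyundecyl)‑6,8‑dimethoxy‑3,4‑dihydro‑1H‑isochromen‑1‑one (carbinol epimers) | CCCCCC(O)CCCCC[C@@H]1Cc2cc(OC)cc(OC)c2C(=O)O1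
F6 | step 2 | 5,7‑dimethoxy‑2‑benzofuran‑1(3H)‑one | COc1cc(OC)c2C(=O)OCc2c1
F0 | step 6 | none | none
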